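**Plan**
- Retrosynthetically the MOM and acetyl groups go first. The furan ring is then cut at O1–C2 and at C3–CH2, which turns C2–C3 back into a diarylalkyne and places the ring D benzyl group on the oxygen of ring B (the benzo ring of the benzofuran).
- This cut is possible because benzofuran C3 carries a CH2 bound to the 2,4-dioxygenated ring D, a cation-stabilised benzyl group that can move from O1 to C3, while ring A sits on C2.
- Further cuts: ring A–C(sp) (Sonogashira), ring B O–CH2 (Mitsunobu), coumarin C3–ring D (Suzuki), coumarin C3=C4 with the lactone C–O (Wittig–lactonisation), and both ring–C(CH3)2 bonds (Claisen rearrangement of prenyl ethers).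
- Forward: the coumarin ring is made first (step 6), joined to ring D (step 9) and to ring B (step 12); the alkyne is installed and coupled to ring A (steps 13 and 16); the furan ring closes last (step 17), followed by deprotection.
- The target has no stereocentre and no stereogenic double bond, so no stereocontrol is needed.

Key step: step 17

Remark: ethyl bromo(triphenylphosphoranylidene)acetate is taken as a stock reagent, made beforehand from the parent ylide and NBS and freed of succinimide, so that no electrophilic bromine meets the vinyl group in step 6.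

**Step 1**
Reactants: 1 2,4-dihydroxybenzaldehyde; 2 1-bromo-3-methylbut-2-ene (prenyl bromide)
Product: 3 2-hydroxy-4-[(3-methylbut-2-en-1-yl)oxy]benzaldehyde
Conditions: K2CO3 (1.1 equiv), acetone, 50 °C
Reagents that add atoms: none
Why: Williamson ether synthesis in which the 2-OH, held in a hydrogen bond to the formyl group, stays untouched so that the 4-OH is alkylated selectively.

**Step 2**
Reactants: 3 2-hydroxy-4-[(3-methylbut-2-en-1-yl)oxy]benzaldehyde
Product: 4 2-(methoxymethoxy)-4-[(3-methylbut-2-en-1-yl)oxy]benzaldehyde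
Conditions: NaH, DMF, 0 °C; then MOMCl, 0 °C → rt
Reagents that add atoms: chloromethyl methyl ether, COCCl
Why: MOM protection of the sodium phenoxide removes the OH···O=C chelate whose bond fixation would otherwise steer the coming rearrangement to C3.

**Step 3**
Reactants: 4 2-(methoxymethoxy)-4-[(3-methylbut-2-en-1-yl)oxy]benzaldehyde
Product: 6 4-hydroxy-2-(methoxymethoxy)-5-(2-methylbut-3-en-2-yl)benzaldehyde, via ortho-dienone 5 (not isolated)
Conditions: PhNEt2, 190 °C, Ar
Reagents that add atoms: none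
Why: Aromatic Claisen rearrangement ([3,3]-sigmatropic shift) delivers the tertiary prenyl carbon to the ring, and since C3 is flanked by two oxygen substituents the shift should go to C5, as in the 2-methoxy series used for licochalcone-type 1,1-dimethylallyl phenols, after which dienone 5 tautomerises to the phenol.

**Step 4**
Reactants: 6 4-hydroxy-2-(methoxymethoxy)-5-(2-methylbut-3-en-2-yl)benzaldehyde
Product: 7 2,4-dihydroxy-5-(2-methylbut-3-en-2-yl)benzaldehyde
Conditions: 2 M aq. HCl, MeOH, 40 °C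
Reagents that add atoms: none
Why: Acid-catalysed acetal methanolysis of the MOM ether next to the formyl group is fast, and brief contact with dilute acid should leave the monosubstituted alkene alone.

**Step 5**
Reactants: 7 2,4-dihydroxy-5-(2-methylbut-3-en-2-yl)benzaldehyde
Product: 8 2-hydroxy-4-(methoxymethoxy)-5-(2-methylbut-3-en-2-yl)benzaldehyde
Conditions: MOMCl (1.05 equiv), K2CO3, acetone, 0 °C → rt
Reagents that add atoms: chloromethyl methyl ether, COCCl
Why: Selective O-alkylation of the non-chelated 4-OH, the same selectivity that step 1 relies on, leaves the salicylaldehyde OH free for lactone formation.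

**Step 6**
Reactants: 8 2-hydroxy-4-(methoxymethoxy)-5-(2-methylbut-3-en-2-yl)benzaldehyde
Product: 10 3-bromo-7-(methoxymethoxy)-6-(2-methylbut-3-en-2-yl)-2H-chromen-2-one, via bromoacrylate 9 (not isolated)
Conditions: Ph3P=C(Br)CO2Et (1.3 equiv), toluene, 110 °C
Reagents that add atoms: ethyl bromo(triphenylphosphoranylidene)acetate, CCOC(=O)C(Br)=P(c1ccccc1)(c1ccccc1)c1ccccc1
Why: Wittig olefination with the stabilised bromo ylide followed by lactonisation of the bromoacrylate isomer that has aryl and ester cis (heating is meant to equilibrate the other isomer) is a known one-pot entry to 3-bromocoumarins from salicylaldehydes.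

**Step 7**
Reactants: 11 5-bromo-2,4-dihydroxybenzaldehyde
Product: 12 5-bromo-2,4-bis(methoxymethoxy)benzaldehyde
Conditions: NaH (2.4 equiv), DMF, 0 °C; then MOMCl (2.4 equiv), 0 °C → rt
Reagents that add atoms: chloromethyl methyl ether, COCCl
Why: Double MOM protection through the bis-phenoxide also caps the chelated 2-OH and provides the two donor ethers that later stabilise the migrating benzyl cation.

**Step 8**
Reactants: 12 5-bromo-2,4-bis(methoxymethoxy)benzaldehyde
Product: 13 2,4-bis(methoxymethoxy)-5-(4,4,5,5-tetramethyl-1,3,2-dioxaborolan-2-yl)benzaldehyde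
Conditions: B2pin2, Pd(dppf)Cl2 (5 mol %), KOAc, 1,4-dioxane, 90 °C
Reagents that add atoms: bis(pinacolato)diboron, CC1(C)OB(OC1(C)C)B1OC(C)(C)C(C)(C)O1
Why: Miyaura borylation under acetate base tolerates the aldehyde and the MOM ethers and turns ring D into the nucleophilic partner.

**Step 9**
Reactants: 10 3-bromo-7-(methoxymethoxy)-6-(2-methylbut-3-en-2-yl)-2H-chromen-2-one; 13 2,4-bis(methoxymethoxy)-5-(4,4,5,5-tetramethyl-1,3,2-dioxaborolan-2-yl)benzaldehyde
Product: 14 5-[7-(methoxymethoxy)-6-(2-methylbut-3-en-2-yl)-2-oxo-2H-chromen-3-yl]-2,4-bis(methoxymethoxy)benzaldehyde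
Conditions: Pd(dppf)Cl2 (5 mol %), K3PO4, 1,4-dioxane–H2O, 80 °C
Reagents that add atoms: none
Why: Suzuki–Miyaura coupling of the activated vinylic bromide at coumarin C3 with an aryl pinacol boronate is the standard way to 3-arylcoumarins and fixes the biaryl bond without ambiguity.

**Step 10**
Reactants: 14 5-[7-(methoxymethoxy)-6-(2-methylbut-3-en-2-yl)-2-oxo-2H-chromen-3-yl]-2,4-bis(methoxymethoxy)benzaldehyde
Product: 15 3-[5-(hydroxymethyl)-2,4-bis(methoxymethoxy)phenyl]-7-(methoxymethoxy)-6-(2-methylbut-3-en-2-yl)-2H-chromen-2-one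
Conditions: NaBH4, THF–MeOH, −10 °C
Reagents that add atoms: none
Why: Hydride 1,2-reduction of the aldehyde at low temperature should be much faster than attack on the hindered 3-aryl coumarin enoate.

**Step 11**
Reactants: 1 2,4-dihydroxybenzaldehyde
Product: 16 2-hydroxy-4-(methoxymethoxy)benzaldehyde
Conditions: MOMCl (1.05 equiv), K2CO3, acetone, 0 °C → rt
Reagents that add atoms: chloromethyl methyl ether, COCCl
Why: Selective MOM protection of the non-chelated 4-OH gives ring B with its ortho OH free for etherification.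

**Step 12**
Reactants: 15 3-[5-(hydroxymethyl)-2,4-bis(methoxymethoxy)phenyl]-7-(methoxymethoxy)-6-(2-methylbut-3-en-2-yl)-2H-chromen-2-one; 16 2-hydroxy-4-(methoxymethoxy)benzaldehyde
Product: 17 2-({5-[7-(methoxymethoxy)-6-(2-methylbut-3-en-2-yl)-2-oxo-2H-chromen-3-yl]-2,4-bis(methoxymethoxy)phenyl}methoxy)-4-(methoxymethoxy)benzaldehyde
Conditions: PPh3, DIAD, THF, 0 °C → rt
Reagents that add atoms: none
Why: Mitsunobu etherification joins the acidic salicylaldehyde OH to the primary, electron-rich benzylic alcohol under neutral conditions and avoids an unstable 2,4-dialkoxybenzyl halide.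

**Step 13**
Reactants: 17 2-({5-[7-(methoxymethoxy)-6-(2-methylbut-3-en-2-yl)-2-oxo-2H-chromen-3-yl]-2,4-bis(methoxymethoxy)phenyl}methoxy)-4-(methoxymethoxy)benzaldehyde
Product: 18 3-(5-{[2-ethynyl-5-(methoxymethoxy)phenoxy]methyl}-2,4-bis(methoxymethoxy)phenyl)-7-(methoxymethoxy)-6-(2-methylbut-3-en-2-yl)-2H-chromen-2-one
Conditions: dimethyl (1-diazo-2-oxopropyl)phosphonate, K2CO3, MeOH–THF, 0 °C → rt
Reagents that add atoms: dimethyl (1-diazo-2-oxopropyl)phosphonate, COP(=O)(OC)C(=[N+]=[N-])C(C)=O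
Why: Ohira–Bestmann (Seyferth–Gilbert) homologation converts the aldehyde into the terminal alkyne under carbonate/methanol conditions that the MOM ethers, the benzyl ether and the coumarin should withstand.

**Step 14**
Reactants: 19 4-iodoresorcinol; 2 1-bromo-3-methylbut-2-ene (prenyl bromide)
Product: 20 2-iodo-5-[(3-methylbut-2-en-1-yl)oxy]phenol
Conditions: K2CO3 (1.0 equiv), acetone, rt
Reagents that add atoms: none
Why: Williamson ether synthesis in which the hydroxyl para to iodine, less shielded and the better nucleophile than the ortho-iodo hydroxyl, should be alkylated preferentially.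

**Step 15**
Reactants: 20 2-iodo-5-[(3-methylbut-2-en-1-yl)oxy]phenol
Product: 24 4-iodo-6-(2-methylbut-3-en-2-yl)-1,3-phenylene diacetate, via aryl acetate 21 (not isolated), via ortho-dienone 22 (not isolated), via phenol monoacetate 23 (not isolated)
Conditions: Ac2O (6 equiv), NaOAc (0.2 equiv), PhNEt2, 185 °C, sealed tube
Reagents that add atoms: acetic anhydride, CC(=O)OC(C)=O
Why: After acetylation of the free phenol, the aromatic Claisen rearrangement should place the 1,1-dimethylallyl group at the open ortho carbon and not at the carbon wedged between the two oxygens, and in situ acetylation of the new phenol suppresses abnormal Claisen rearrangement and cyclisation onto the alkene.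

**Step 16**
Reactants: 18 3-(5-{[2-ethynyl-5-(methoxymethoxy)phenoxy]methyl}-2,4-bis(methoxymethoxy)phenyl)-7-(methoxymethoxy)-6-(2-methylbut-3-en-2-yl)-2H-chromen-2-one; 24 4-iodo-6-(2-methylbut-3-en-2-yl)-1,3-phenylene diacetate
Product: 25 4-{[2-({5-[7-(methoxymethoxy)-6-(2-methylbut-3-en-2-yl)-2-oxo-2H-chromen-3-yl]-2,4-bis(methoxymethoxy)phenyl}methoxy)-4-(methoxymethoxy)phenyl]ethynyl}-6-(2-methylbut-3-en-2-yl)-1,3-phenylene diacetate
Conditions: PdCl2(PPh3)2 (3 mol %), CuI (5 mol %), Et3N, THF, 40 °C, degassed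
Reagents that add atoms: none
Why: Sonogashira coupling of the aryl iodide with the terminal alkyne uses only a tertiary amine base, which spares the aryl acetates, and with no free ortho hydroxyl present no premature cyclisation can occur.

**Step 17**
Reactants: 25 4-{[2-({5-[7-(methoxymethoxy)-6-(2-methylbut-3-en-2-yl)-2-oxo-2H-chromen-3-yl]-2,4-bis(methoxymethoxy)phenyl}methoxy)-4-(methoxymethoxy)phenyl]ethynyl}-6-(2-methylbut-3-en-2-yl)-1,3-phenylene diacetate
Product: 26 4-[3-({5-[7-(methoxymethoxy)-6-(2-methylbut-3-en-2-yl)-2-oxo-2H-chromen-3-yl]-2,4-bis(methoxymethoxy)phenyl}methyl)-6-(methoxymethoxy)-1-benzofuran-2-yl]-6-(2-methylbut-3-en-2-yl)-1,3-phenylene diacetate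
Conditions: PtCl2 (10 mol %), CO (1 atm), toluene (0.02 M), 80 °C
Reagents that add atoms: none
Why: PtCl2, a π-acid of divalent platinum made more electrophilic by CO, binds the alkyne of 25, and the benzyl ether oxygen of ring B adds anti in a 5-endo-dig closure that forms O1–C2 and gives a 3-platinated benzofuranyl oxonium ion. The 2,4-bis(methoxymethoxy)benzyl group of ring D then leaves the oxonium oxygen as a well-stabilised cation within the ion pair (or in a concerted 1,3-shift) and is captured by the C3–Pt bond, which forms C3–CH2 and releases PtCl2. The closest known reaction type is the PtCl2-catalysed carboalkoxylation of 2-alkynylphenyl benzyl, allyl and α-alkoxyalkyl ethers to 3-substituted benzofurans. The furan ring is the only ring closed, its mode is 5-endo-dig, and no stereocentre arises. The step needs a choice between the two ortho oxygens on the alkyne and clean delivery of the benzyl group to C3: the ring A oxygens are acetates, too weakly nucleophilic to attack and unable to pass on a carbon group, whereas the ring B oxygen carries the only migrating group and all other MOM ethers are remote from the alkyne. High dilution and transfer within the ion pair should keep the benzyl cation from alkylating other electron-rich ring positions.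

**Step 18**
Reactants: 26 4-[3-({5-[7-(methoxymethoxy)-6-(2-methylbut-3-en-2-yl)-2-oxo-2H-chromen-3-yl]-2,4-bis(methoxymethoxy)phenyl}methyl)-6-(methoxymethoxy)-1-benzofuran-2-yl]-6-(2-methylbut-3-en-2-yl)-1,3-phenylene diacetate
Product: 27 3-[5-({2-[2,4-dihydroxy-5-(2-methylbut-3-en-2-yl)phenyl]-6-(methoxymethoxy)-1-benzofuran-3-yl}methyl)-2,4-bis(methoxymethoxy)phenyl]-7-(methoxymethoxy)-6-(2-methylbut-3-en-2-yl)-2H-chromen-2-one
Conditions: K2CO3 (0.3 equiv), MeOH–THF, 0 °C → rt
Reagents that add atoms: none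
Why: Base-catalysed transesterification with methanol removes the two aryl acetates under conditions to which MOM ethers are inert and under which the coumarin lactone should persist.

**Step 19**
Reactants: 27 3-[5-({2-[2,4-dihydroxy-5-(2-methylbut-3-en-2-yl)phenyl]-6-(methoxymethoxy)-1-benzofuran-3-yl}methyl)-2,4-bis(methoxymethoxy)phenyl]-7-(methoxymethoxy)-6-(2-methylbut-3-en-2-yl)-2H-chromen-2-one
Product: 28 3-[5-({2-[2,4-dihydroxy-5-(2-methylbut-3-en-2-yl)phenyl]-6-hydroxy-1-benzofuran-3-yl}methyl)-2,4-dihydroxyphenyl]-7-hydroxy-6-(2-methylbut-3-en-2-yl)-2H-chromen-2-one (CNP0380243.0)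
Conditions: 2 M aq. HCl, MeOH–THF, 40 °C
Reagents that add atoms: none
Why: Acid-catalysed acetal methanolysis cleaves the four MOM ethers, and dilute acid at moderate temperature should not protonate the monosubstituted alkenes of the 1,1-dimethylallyl groups next to the freed phenols.

**Compound list**
1 | 2,4-dihydroxybenzaldehyde | O=Cc1ccc(O)cc1O | starting material
2 | 1-bromo-3-methylbut-2-ene (prenyl bromide) | CC(C)=CCBr | starting material
3 | 2-hydroxy-4-[(3-methylbut-2-en-1-yl)oxy]benzaldehyde | CC(C)=CCOc1ccc(C=O)c(O)c1 | intermediate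
4 | 2-(methoxymethoxy)-4-[(3-methylbut-2-en-1-yl)oxy]benzaldehyde | COCOc1cc(OCC=C(C)C)ccc1C=O | intermediate
5 | 6-(methoxymethoxy)-3-(2-methylbut-3-en-2-yl)-4-oxocyclohexa-1,5-diene-1-carbaldehyde (Claisen ortho-dienone, racemic, not isolated) | O=CC1=CC(C(C)(C)C=C)C(=O)C=C1OCOC | intermediate
6 | 4-hydroxy-2-(methoxymethoxy)-5-(2-methylbut-3-en-2-yl)benzaldehyde | COCOc1cc(O)c(C(C)(C)C=C)cc1C=O | intermediate
7 | 2,4-dihydroxy-5-(2-methylbut-3-en-2-yl)benzaldehyde | C=CC(C)(C)c1cc(C=O)c(O)cc1O | intermediate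
8 | 2-hydroxy-4-(methoxymethoxy)-5-(2-methylbut-3-en-2-yl)benzaldehyde | COCOc1cc(O)c(C=O)cc1C(C)(C)C=C | intermediate
9 | ethyl (E)-2-bromo-3-[2-hydroxy-4-(methoxymethoxy)-5-(2-methylbut-3-en-2-yl)phenyl]prop-2-enoate (not isolated) | CCOC(=O)/C(Br)=C\c1cc(C(C)(C)C=C)c(OCOC)cc1O | intermediate
10 | 3-bromo-7-(methoxymethoxy)-6-(2-methylbut-3-en-2-yl)-2H-chromen-2-one | COCOc1cc2oc(=O)c(Br)cc2cc1C(C)(C)C=C | intermediate
11 | 5-bromo-2,4-dihydroxybenzaldehyde | O=Cc1cc(Br)c(O)cc1O | starting material
12 | 5-bromo-2,4-bis(methoxymethoxy)benzaldehyde | COCOc1cc(OCOC)c(C=O)cc1Br | intermediate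
13 | 2,4-bis(methoxymethoxy)-5-(4,4,5,5-tetramethyl-1,3,2-dioxaborolan-2-yl)benzaldehyde | COCOc1cc(OCOC)c(C=O)cc1B1OC(C)(C)C(C)(C)O1 | intermediate
14 | 5-[7-(methoxymethoxy)-6-(2-methylbut-3-en-2-yl)-2-oxo-2H-chromen-3-yl]-2,4-bis(methoxymethoxy)benzaldehyde | COCOc1cc(OCOC)c(C=O)cc1-c1cc2cc(C(C)(C)C=C)c(OCOC)cc2oc1=O | intermediate
15 | 3-[5-(hydroxymethyl)-2,4-bis(methoxymethoxy)phenyl]-7-(methoxymethoxy)-6-(2-methylbut-3-en-2-yl)-2H-chromen-2-one | COCOc1cc(OCOC)c(CO)cc1-c1cc2cc(C(C)(C)C=C)c(OCOC)cc2oc1=O | intermediate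
16 | 2-hydroxy-4-(methoxymethoxy)benzaldehyde | COCOc1ccc(C=O)c(O)c1 | intermediate
17 | 2-({5-[7-(methoxymethoxy)-6-(2-methylbut-3-en-2-yl)-2-oxo-2H-chromen-3-yl]-2,4-bis(methoxymethoxy)phenyl}methoxy)-4-(methoxymethoxy)benzaldehyde | COCOc1ccc(C=O)c(OCc2cc(-c3cc4cc(C(C)(C)C=C)c(OCOC)cc4oc3=O)c(OCOC)cc2OCOC)c1 | intermediate
18 | 3-(5-{[2-ethynyl-5-(methoxymethoxy)phenoxy]methyl}-2,4-bis(methoxymethoxy)phenyl)-7-(methoxymethoxy)-6-(2-methylbut-3-en-2-yl)-2H-chromen-2-one | C#Cc1ccc(OCOC)cc1OCc1cc(-c2cc3cc(C(C)(C)C=C)c(OCOC)cc3oc2=O)c(OCOC)cc1OCOC | intermediate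
19 | 4-iodoresorcinol (4-iodobenzene-1,3-diol) | Oc1ccc(I)c(O)c1 | starting material
20 | 2-iodo-5-[(3-methylbut-2-en-1-yl)oxy]phenol | CC(C)=CCOc1ccc(I)c(O)c1 | intermediate
21 | 2-iodo-5-[(3-methylbut-2-en-1-yl)oxy]phenyl acetate (not isolated) | CC(=O)Oc1cc(OCC=C(C)C)ccc1I | intermediate
22 | 6-iodo-4-(2-methylbut-3-en-2-yl)-3-oxocyclohexa-1,5-dien-1-yl acetate (Claisen ortho-dienone, racemic, not isolated) | CC(=O)OC1=CC(=O)C(C(C)(C)C=C)C=C1I | intermediate
23 | 5-hydroxy-2-iodo-4-(2-methylbut-3-en-2-yl)phenyl acetate (not isolated) | CC(=O)Oc1cc(O)c(C(C)(C)C=C)cc1I | intermediate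
24 | 4-iodo-6-(2-methylbut-3-en-2-yl)-1,3-phenylene diacetate | CC(=O)Oc1cc(OC(C)=O)c(C(C)(C)C=C)cc1I | intermediate
25 | 4-{[2-({5-[7-(methoxymethoxy)-6-(2-methylbut-3-en-2-yl)-2-oxo-2H-chromen-3-yl]-2,4-bis(methoxymethoxy)phenyl}methoxy)-4-(methoxymethoxy)phenyl]ethynyl}-6-(2-methylbut-3-en-2-yl)-1,3-phenylene diacetate | CC(=O)Oc1cc(OC(C)=O)c(C(C)(C)C=C)cc1C#Cc1ccc(OCOC)cc1OCc1cc(-c2cc3cc(C(C)(C)C=C)c(OCOC)cc3oc2=O)c(OCOC)cc1OCOC | intermediate
26 | 4-[3-({5-[7-(methoxymethoxy)-6-(2-methylbut-3-en-2-yl)-2-oxo-2H-chromen-3-yl]-2,4-bis(methoxymethoxy)phenyl}methyl)-6-(methoxymethoxy)-1-benzofuran-2-yl]-6-(2-methylbut-3-en-2-yl)-1,3-phenylene diacetate | C=CC(C)(C)c1cc(-c2oc3cc(OCOC)ccc3c2Cc2cc(-c3cc4cc(C(C)(C)C=C)c(OCOC)cc4oc3=O)c(OCOC)cc2OCOC)c(OC(C)=O)cc1OC(C)=O | intermediate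
27 | 3-[5-({2-[2,4-dihydroxy-5-(2-methylbut-3-en-2-yl)phenyl]-6-(methoxymethoxy)-1-benzofuran-3-yl}methyl)-2,4-bis(methoxymethoxy)phenyl]-7-(methoxymethoxy)-6-(2-methylbut-3-en-2-yl)-2H-chromen-2-one | C=CC(C)(C)c1cc(-c2oc3cc(OCOC)ccc3c2Cc2cc(-c3cc4cc(C(C)(C)C=C)c(OCOC)cc4oc3=O)c(OCOC)cc2OCOC)c(O)cc1O | intermediate
28 | 3-[5-({2-[2,4-dihydroxy-5-(2-methylbut-3-en-2-yl)phenyl]-6-hydroxy-1-benzofuran-3-yl}methyl)-2,4-dihydroxyphenyl]-7-hydroxy-6-(2-methylbut-3-en-2-yl)-2H-chromen-2-one (CNP0380243.0) | C=CC(C)(C)c1cc(-c2oc3cc(O)ccc3c2Cc2cc(-c3cc4cc(C(C)(C)C=C)c(O)cc4oc3=O)c(O)cc2O)c(O)cc1O | target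

**Totals**
Total step count: 19. Longest linear sequence: 14 steps (steps 1–6, 9, 10, 12, 13, 16, 17, 18, 19).

**Steps most likely to fail**

Step 17. The platinated oxonium intermediate may lose the benzyl group to stray nucleophiles and protodemetalate to the C3–H benzofuran, the two vinyl groups may tie up the catalyst, or traces of HCl may erode MOM ethers. In that case the two bonds would be made one after the other. Setting out from 16, Ohira–Bestmann homologation would give 2-ethynyl-5-(methoxymethoxy)phenol F1. Sonogashira coupling of F1 with 24 would give 4-{[2-hydroxy-4-(methoxymethoxy)phenyl]ethynyl}-6-(2-methylbut-3-en-2-yl)-1,3-phenylene diacetate F2. Warming F2 with CuI and Et3N (5-endo-dig hydroalkoxylation) would close it to 4-[6-(methoxymethoxy)-1-benzofuran-2-yl]-6-(2-methylbut-3-en-2-yl)-1,3-phenylene diacetate F3. Friedel–Crafts benzylation of F3 at C3 with alcohol 15 under catalytic Sc(OTf)3 in CH2Cl2 at 0 °C would return to the route at 26.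

Step 6. The olefination may give mainly the bromoacrylate isomer that cannot lactonise, and thermal equilibration may be incomplete or accompanied by decomposition. The coumarin would then be closed by a tethered aldol condensation, in which geometry is not an issue. Setting out from 13, palladium-catalysed coupling with ethyl bromoacetate (Pd(OAc)2, tri-o-tolylphosphine, K3PO4, THF–H2O) would give ethyl 2-[5-formyl-2,4-bis(methoxymethoxy)phenyl]acetate F4. Saponification with LiOH would give 2-[5-formyl-2,4-bis(methoxymethoxy)phenyl]acetic acid F5. Esterification of F5 with the phenol of 8 (EDC, DMAP) would give 2-formyl-5-(methoxymethoxy)-4-(2-methylbut-3-en-2-yl)phenyl 2-[5-formyl-2,4-bis(methoxymethoxy)phenyl]acetate F6. Treatment of F6 with DBU (intramolecular Knoevenagel condensation of Perkin type) would return to the route at 14, replacing steps 6 and 9.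

Step 3. The rearrangement may go partly to the crowded carbon between the two oxygens, and the product phenol may undergo abnormal Claisen rearrangement or cyclise onto its alkene on prolonged heating. The quaternary carbon would then be set by cross-coupling. Setting out from 12, a γ-selective, ligand-controlled Suzuki–Miyaura coupling with 3,3-dimethylallylboronic acid pinacol ester (palladium with a bulky biarylphosphine, aqueous K3PO4, MeCN, 70 °C) would give 2,4-bis(methoxymethoxy)-5-(2-methylbut-3-en-2-yl)benzaldehyde F7. Cleavage of both MOM ethers of F7 with dilute HCl in methanol would return to the route at 7, replacing steps 1–4.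

**Further compounds**
F1 | step 17 | 2-ethynyl-5-(methoxymethoxy)phenol | C#Cc1ccc(OCOC)cc1O
F2 | step 17 | 4-{[2-hydroxy-4-(methoxymethoxy)phenyl]ethynyl}-6-(2-methylbut-3-en-2-yl)-1,3-phenylene diacetate | CC(=O)Oc1cc(OC(C)=O)c(C(C)(C)C=C)cc1C#Cc1ccc(OCOC)cc1O
F3 | step 17 | 4-[6-(methoxymethoxy)-1-benzofuran-2-yl]-6-(2-methylbut-3-en-2-yl)-1,3-phenylene diacetate | CC(=O)Oc1cc(OC(C)=O)c(C(C)(C)C=C)cc1-c1cc2ccc(OCOC)cc2o1
F4 | step 6 | ethyl 2-[5-formyl-2,4-bis(methoxymethoxy)phenyl]acetate | CCOC(=O)Cc1cc(C=O)c(OCOC)cc1OCOC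
F5 | step 6 | 2-[5-formyl-2,4-bis(methoxymethoxy)phenyl]acetic acid | OC(=O)Cc1cc(C=O)c(OCOC)cc1OCOC
F6 | step 6 | 2-formyl-5-(methoxymethoxy)-4-(2-methylbut-3-en-2-yl)phenyl 2-[5-formyl-2,4-bis(methoxymethoxy)phenyl]acetate | COCOc1cc(OC(=O)Cc2cc(C=O)c(OCOC)cc2OCOC)c(C=O)cc1C(C)(C)C=C
F7 | step 3 | 2,4-bis(methoxymethoxy)-5-(2-methylbut-3-en-2-yl)benzaldehyde | COCOc1cc(OCOC)c(C=O)cc1C(C)(C)C=C
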